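**Stalled capture.** The other capture product barely rose in ochre after its second reading. Ochre read 19.4% at 2.50 d and 21.0% at 6.00 d, while its target went from 18.8% to 34.0%. So I treated the second nucleophile as the limiting reagent and kept books on it.

| flask | substrate | first nucleophile | second nucleophile | remark | time |
|---|---|---|---|---|---|
| ochre | 0.050 M | 1.8 equiv | 2 equiv | run made earlier |  |
| teal | 0.050 M | 1.8 equiv | 1 equiv | run made earlier |  |
| red | 0.050 M | 1.8 equiv | 1.5 equiv | run made earlier |  |
| blue | 0.025 M | 1.8 equiv | 2 equiv | run made earlier |  |
| north-east | 0.050 M | 1.80 equiv | 2.00 equiv (fed, over 8.0 d) | all else is in the flask from the start; the feed brings no volume worth counting | 10 d |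
| north-west | 0.050 M | 1.80 equiv | 2.00 equiv (fed, over 50 h) | all else is in the flask from the start; the feed brings no volume worth counting | 10 d |
| north | 0.050 M | 1.80 equiv | 2.00 equiv | everything together at the start | 10 d |
| east | 0.050 M | 1.80 equiv (fed, over 8.0 d) | 2.00 equiv | all else is in the flask from the start; the feed brings no volume worth counting | 10 d |

| run | time / d | other capture product / % | target / % |
|---|---|---|---|
| ochre | 1.25 | 17.0 | 11.1 |
| ochre | 2.50 | 19.4 | 18.8 |
| ochre | 4.00 | 19.2 | 27.4 |
| ochre | 5.00 | 21.3 | 29.3 |
| ochre | 6.00 | 21.0 | 34.0 |
| teal | 1.25 | 14.2 | 9.8 |
| teal | 2.50 | 17.0 | 19.5 |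
| teal | 4.00 | 18.1 | 29.2 |
| teal | 5.00 | 19.2 | 31.3 |
| teal | 6.00 | 18.0 | 34.4 |
| red | 0.500 | 13.4 | 4.6 |
| red | 1.67 | 15.8 | 13.3 |
| red | 3.00 | 20.0 | 19.2 |
| red | 4.00 | 17.1 | 27.4 |
| red | 6.00 | 21.4 | 33.3 |
| blue | 0.500 | 10.6 | 1.1 |
| blue | 1.67 | 16.0 | 8.0 |
| blue | 3.00 | 20.8 | 15.3 |
| blue | 4.00 | 20.3 | 16.4 |
| blue | 6.00 | 21.0 | 20.5 |

(readings scatter by 1 percentage point)



- the flask with the highest amount of other capture product, in percent of the substrate charged ("all alike" if they lie within 1.5 percentage points) (north-east / north-west / north / east / all alike)
- final other capture product, as a percentage of the substrate charged, in north-east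
- final other capture product, as a percentage of the substrate charged, in north-west
- final other capture product, as a percentage of the substrate charged, in north
- final other capture product, as a percentage of the substrate charged, in east

**The ledger.** Teal was charged 1 equiv, so its last reading, 18.0%, is directly the capture share, the fraction of the charged second nucleophile that ends in other capture product. Ochre was charged 2 equiv. Capture took 10.5% of that charge. I booked the other 89.5% as lost by a route I could not read. Teal, at half the charge, kept a larger share than ochre. So I took the loss to grow faster with the standing amount than the capture did.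

**My reckoning.** I expected the feed in north-east to hold the standing amount down. North-east takes 4.00 d to bring in one teal charge, longer than the 1.25 d by which teal already read 14.2%. So I gave north-east teal's share, which makes 36.0%. I put north-west between ochre's reading and that figure. North and east hold the second nucleophile from the start, so I gave both about ochre's 21.0%.

**The forecast.** It named east. It gave north-east 7% (3% to 16%), north-west 12.5% (8% to 20%), north 21% (19.5% to 23%) and east 23% (16% to 33%). Its ground was this: “Slow feeding starves that early window”. We parted on the feeds, since its north-east lay below mine.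

**The flasks.** North-east gave 35.5%, north-west 31.8%, north 21.3% and east 23.2%, so north-east stood highest.

    substrate ⇌ intermediate (K = 0.00220, k = 0.00110 min⁻¹)
    first nucleophile + intermediate → target (k = 0.520 M⁻¹ min⁻¹)
    second nucleophile + intermediate → other capture product (k = 4.90 M⁻¹ min⁻¹)
    substrate ⇌ dormant form (K = 0.320, k = 2.10 × 10⁻⁴ min⁻¹)
    2 second nucleophile → self-condensation product (k = 0.0500 M⁻¹ min⁻¹)

**The share.** The capture share in north-east was 17.7%, close to teal's last reading, 18.0%. In north-west, fed over 50 h, it was 15.9%. In north it was 10.6%. Self-condensation is a part of the reason for north-east's lead over north: with that step taken out, the lead went from 14 percentage points to −22 points.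

The data were generated by integration with made-up constants; the scatter is artificial.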